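What interests me in these flasks is the leftover: the initiator still standing once the impurity has taken its share, if it takes that share one for one.

| flask | free monomer | initiator | impurity | remark | time |
|---|---|---|---|---|---|
| north-west | 3 M | 5 mol% | 95 mM | the very flask that is asked about, followed so far |  |
| east | 3 M | 2.5 mol% | 95 mM | run made earlier |  |
| flask | 3.0 M | 5 mol% | 95 mM |  | 2.0 h |

| run | time / min | monomer in chains / % | free monomer / % |
|---|---|---|---|
| north-west | 5.00 | 2.1 | 97.8 |
| north-west | 10.0 | 7.8 | 93.0 |
| north-west | 15.0 | 13.6 | 86.4 |
| north-west | 20.0 | 19.8 | 79.7 |
| north-west | 25.0 | 27.3 | 73.0 |
| east | 4.00 | 0 | 99.8 |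
| east | 12.0 | 0.4 | 99.2 |
| east | 20.0 | 1.0 | 99.5 |
| east | 30.0 | 1.1 | 98.9 |
| east | 50.0 | 2.1 | 98.2 |

(readings scatter by 0.3 percentage points)

- the average divides the monomer in chains by the number of chains begun, living and dead together
- the earlier runs do not show the number of chains; that part of a forecast is a guess

* average number of monomer units in a chain (chains begun, living or dead) at 2.0 h
* part of the free monomer that has reacted at 2.0 h

I fold the charges into one number, charged [initiator] over charged [impurity]:

cover ratio, north-west run and asked flask = 1.58

cover ratio, east run = 0.789

This cover ratio says how many times the initiator covers the impurity, if they pair one for one, and at one the pairing changes from one limiting partner to the other. Above one, the impurity is the limiting reagent of that pairing. The readings fit: the north-west run, above one, is down to 73.0% free monomer at 25.0 min, while the east run, below it, still holds 98.2% at 50.0 min.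

If each leftover initiator begins a chain, the asked flask has:

chains = [impurity] × (cover ratio less one) = 0.0550 M

whole charge per chain = 54.5

I expect dp to be that figure times the part reacted. But one number is not enough: it holds no time, so I do not read c from it, and the east run, below one, still shows 2.1% in chains at 50.0 min against a scatter of 0.3 percentage points.

The forecast says “the impurity evidently kills the active species” and gives dp 27 (16 to 55) and c 91% (79% to 99%). Its dp is lower than my reckoning, which at its c gives 49.6.

The flask gives dp 53.9 and c 85.4%.

    monomer in chains + living end → free monomer + living end, rate k1*[living end] as long as [monomer in chains] is above zero (k = 0.167 min⁻¹)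
    free monomer + initiator → living end + monomer in chains (k = 0.0182 L mol⁻¹ min⁻¹)
    free monomer + living end → monomer in chains + living end, rate k3*[living end]*[free monomer] (k = 0.585 L mol⁻¹ min⁻¹)
    free monomer + initiator → spent initiator A (k = 0.00213 L mol⁻¹ min⁻¹)
    initiator + impurity → spent initiator B (k = 124 L mol⁻¹ min⁻¹)

In the asked flask at 2.00 h, free monomer has a half-life of 0.42 h by the growth step against 13 d by the chain-starting step, and at 0.721 h the growth step uses it 190 times as fast as the chain-starting step. Living end in that flask stands at 0.0474 M at 2.00 h, less than the 0.0550 M from the cover ratio.

For the neighbour with 2 mol% of initiator, the cover ratio is 0.632, below one, so I expect no leftover and 36.8% of the impurity uncovered. That neighbour ends with 37% of its impurity, 0% of its initiator, c 2.73% and dp 189.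

The readings are simulated on assumed constants; scatter was added.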